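Ring A (C1–C5, C10) is cut across C2–C3 and C4–C5. The quaternary C4 (C19 methyl, C18 carboxyl) next to the C5 methine maps onto methacrolein, and C5–C10–C1–C2 onto an (E)-1-alkyl-2-methyl-3-silyloxy diene. One catalytic, enantioselective exo Diels–Alder reaction closes ring A, sets C4 and C5, and leaves a C1=C10 silyl enol ether through which C9 is later attached to C10. The diene carries C6–C8/C17 as a but-3-enyl chain (C8 masked as a terminal alkene, not an acetal that strong silyl Lewis acids would ionise) and a triisopropylsilyl enol ether that resists the acidic catalyst. Ring B follows by samarium ketyl–enoate closure of C8–C9.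

Key step: step 3

Remarks on the chemistry:
- Labdane numbering is used for all intermediates; β is the face of the C19/C20 methyl groups, α the opposite face.
- C8 is oxidised to the methyl ketone only in step 10.
- The catalyst antipode in step 3 is assigned from the usual pre-transition-state model for 2-substituted acroleins (formyl C–H···O contact, enal stacked on the cis phenyl ring). It is assumed that this model holds for diene 5; if it does not, the mirror-image catalyst is used.

Step 1
Reactants: 1 pent-4-enal; 2 3-(triphenylphosphoranylidene)butan-2-one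
Product: 3 (E)-3-methylocta-3,7-dien-2-one
Conditions: toluene, 90 °C
Reagents that add atoms: none
Why: Wittig olefination with a stabilised, α-branched acyl ylide should give the trisubstituted enone with E geometry, which later fixes the trans relationship at C5.

Step 2
Reactants: 3 (E)-3-methylocta-3,7-dien-2-one
Product: 5 (E)-3-methyl-2-(triisopropylsilyloxy)octa-1,3,7-triene, via lithium dienolate 4 (not isolated)
Conditions: LiN(i-Pr)2, THF, −78 °C; then i-Pr3SiOTf, −78 → 0 °C
Reagents that add atoms: triisopropylsilyl trifluoromethanesulfonate, CC(C)[Si](C(C)C)(C(C)C)OS(=O)(=O)C(F)(F)F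
Why: Kinetic deprotonation of the acetyl methyl group (α′, not γ) and O-silylation give the cross-conjugated 2-silyloxy diene with the E alkene untouched (regioselective silyl enol ether formation).

Step 3
Reactants: 5 (E)-3-methyl-2-(triisopropylsilyloxy)octa-1,3,7-triene; 6 methacrolein
Product: 7 (1R,2R)-2-(but-3-en-1-yl)-1,3-dimethyl-4-(triisopropylsilyloxy)cyclohex-3-ene-1-carbaldehyde
Conditions: 6 (3 equiv), (R)-tetrahydro-1-(2-methylphenyl)-3,3-diphenyl-1H,3H-pyrrolo[1,2-c][1,3,2]oxazaborole (20 mol %), Tf2NH (18 mol %), CH2Cl2, −78 °C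
Reagents that add atoms: none
Why: The formyl oxygen of 6 binds the boron of the N-protonated oxazaborolidine, and the s-trans enal then undergoes a concerted, asynchronous [4+2] addition in which the nucleophilic CH2 terminus of the diene (C2) bonds to the β-carbon C3 and the alkyl-bearing terminus C5 to the α-carbon C4; the closest known reaction type is the oxazaborolidinium-catalysed enantioselective Diels–Alder reaction of 2-substituted acroleins with 2-silyloxy-1,3-dienes. Ring A is closed by the intermolecular cycloaddition itself (σ bonds C2–C3 and C4–C5 formed suprafacially on both partners), leaving the C1=C10 silyl enol ether. C4 is set by the catalyst, whose cis phenyl ring screens one face of the bound enal so that the diene should add to the Si face of the α-carbon and give 4R. C5 is set relative to C4 by the exo position of the formyl group together with the E geometry of the diene, which places H-5 cis to the formyl carbon and the C6 chain cis to the C19 methyl. Regiochemistry is secured because the silyloxy group and the 1-alkyl group direct to the same adduct. The exo preference is expected from the α-methyl group of the dienophile and the bulky silyloxy- and methyl-substituted interior of the diene, which disfavour a catalyst-bound formyl group under the diene; the triisopropylsilyl ether and the plain butenyl chain give the acid nothing to cleave or ionise.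

Step 4
Reactants: 7 (1R,2R)-2-(but-3-en-1-yl)-1,3-dimethyl-4-(triisopropylsilyloxy)cyclohex-3-ene-1-carbaldehyde
Product: 8 (1R,2R)-2-(but-3-en-1-yl)-1,3-dimethyl-4-(triisopropylsilyloxy)cyclohex-3-ene-1-carboxylic acid
Conditions: NaClO2, NaH2PO4, 2-methylbut-2-ene (excess), t-BuOH/H2O, 0 °C
Reagents that add atoms: sodium chlorite, [Na+].[O-]Cl=O
Why: Pinnick oxidation converts the hindered, non-epimerisable aldehyde into the acid, and the excess alkene scavenger should intercept HOCl before it reaches the silyl enol ether or the vinyl group.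

Step 5
Reactants: 8 (1R,2R)-2-(but-3-en-1-yl)-1,3-dimethyl-4-(triisopropylsilyloxy)cyclohex-3-ene-1-carboxylic acid
Product: 9 benzyl (1R,2R)-2-(but-3-en-1-yl)-1,3-dimethyl-4-(triisopropylsilyloxy)cyclohex-3-ene-1-carboxylate
Conditions: BnBr, K2CO3, DMF, rt
Reagents that add atoms: benzyl bromide, BrCc1ccccc1
Why: SN2 alkylation of the carboxylate avoids attack at the hindered acyl carbon and installs an ester that is removed by hydrogenolysis in the last step.

Step 6
Reactants: 9 benzyl (1R,2R)-2-(but-3-en-1-yl)-1,3-dimethyl-4-(triisopropylsilyloxy)cyclohex-3-ene-1-carboxylate; 10 methyl 3,3-dimethoxypropanoate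
Product: 11 benzyl (1R,2R,3S)-2-(but-3-en-1-yl)-3-(1,3-dimethoxy-3-oxopropyl)-1,3-dimethyl-4-oxocyclohexane-1-carboxylate (both epimers at the methoxy carbon C9)
Conditions: 10 (1.5 equiv), Me3SiOTf (1.2 equiv), CH2Cl2, −78 → −40 °C; aq. NaHCO3
Reagents that add atoms: none
Why: Mukaiyama-type addition of the tetrasubstituted silyl enol ether to the oxocarbenium ion from the acetal forms C9–C10 and the C10 quaternary centre; the electrophile should add to the α face, anti to the C5 butenyl chain that A(1,2) strain with the C10 methyl holds pseudoaxial, giving 10β-CH3.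

Step 7
Reactants: 11 benzyl (1R,2R,3S)-2-(but-3-en-1-yl)-3-(1,3-dimethoxy-3-oxopropyl)-1,3-dimethyl-4-oxocyclohexane-1-carboxylate
Product: 12 benzyl (1R,2R,3R)-2-(but-3-en-1-yl)-3-[(E)-3-methoxy-3-oxoprop-1-en-1-yl]-1,3-dimethyl-4-oxocyclohexane-1-carboxylate
Conditions: LiN(SiMe3)2 (2.5 equiv), THF, −78 → 0 °C; aq. NH4Cl
Reagents that add atoms: none
Why: E1cB elimination of methoxide from the ester enolate should give the (E)-enoate, while the excess base holds the C1 ketone as its enolate so that the liberated methoxide cannot attack it.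

Step 8
Reactants: 12 benzyl (1R,2R,3R)-2-(but-3-en-1-yl)-3-[(E)-3-methoxy-3-oxoprop-1-en-1-yl]-1,3-dimethyl-4-oxocyclohexane-1-carboxylate
Product: 14 benzyl (1R,5R,6R)-6-(but-3-en-1-yl)-5-[(E)-3-methoxy-3-oxoprop-1-en-1-yl]-1,5-dimethyl-4-(trifluoromethanesulfonyloxy)cyclohex-3-ene-1-carboxylate, via potassium enolate 13 (not isolated)
Conditions: KN(SiMe3)2, THF, −78 °C; then PhNTf2, −78 → 0 °C
Reagents that add atoms: N-phenylbis(trifluoromethanesulfonimide), FC(F)(F)S(=O)(=O)N(c1ccccc1)S(=O)(=O)C(F)(F)F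
Why: Enolisation is possible only towards C2 because C10 is quaternary, and O-sulfonylation of the potassium enolate gives the C1=C2 enol triflate (enol triflate formation).

Step 9
Reactants: 14 benzyl (1R,5R,6R)-6-(but-3-en-1-yl)-5-[(E)-3-methoxy-3-oxoprop-1-en-1-yl]-1,5-dimethyl-4-(trifluoromethanesulfonyloxy)cyclohex-3-ene-1-carboxylate
Product: 15 benzyl (1R,5R,6R)-6-(but-3-en-1-yl)-5-[(E)-3-methoxy-3-oxoprop-1-en-1-yl]-1,5-dimethylcyclohex-3-ene-1-carboxylate
Conditions: Pd(OAc)2 (5 mol %), PPh3 (10 mol %), HCO2H, n-Bu3N, DMF, 60 °C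
Reagents that add atoms: none
Why: Palladium-catalysed formate reduction of the enol triflate removes the C1 oxygen and leaves a C1=C2 alkene that is saturated in step 16; enoate, vinyl group and benzyl ester should not react under these homogeneous conditions.

Step 10
Reactants: 15 benzyl (1R,5R,6R)-6-(but-3-en-1-yl)-5-[(E)-3-methoxy-3-oxoprop-1-en-1-yl]-1,5-dimethylcyclohex-3-ene-1-carboxylate
Product: 16 benzyl (1R,5R,6R)-5-[(E)-3-methoxy-3-oxoprop-1-en-1-yl]-1,5-dimethyl-6-(3-oxobutyl)cyclohex-3-ene-1-carboxylate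
Conditions: PdCl2 (10 mol %), CuCl (1 equiv), O2 (1 atm), DMF/H2O 7:1, rt
Reagents that add atoms: water, O
Why: Tsuji–Wacker oxidation is selective for the monosubstituted terminal alkene and delivers oxygen to C8 (Markovnikov), while the hindered ring alkene and the electron-poor enoate are inert.

Step 11
Reactants: 16 benzyl (1R,5R,6R)-5-[(E)-3-methoxy-3-oxoprop-1-en-1-yl]-1,5-dimethyl-6-(3-oxobutyl)cyclohex-3-ene-1-carboxylate
Product: 17 benzyl (1R,4aS,5R,6R,8aR)-6-hydroxy-5-(2-methoxy-2-oxoethyl)-1,4a,6-trimethyl-1,2,4a,5,6,7,8,8a-octahydronaphthalene-1-carboxylate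
Conditions: SmI2 (2.5 equiv), HMPA, t-BuOH, THF, −78 °C
Reagents that add atoms: none
Why: Divalent samarium generates the C8 ketyl, which adds 6-exo-trig to C9 of the enoate (ketyl–olefin radical cyclisation) through a chair transition state with the enoate and the bulky samarium-bound oxygen equatorial and the methyl group axial; this should give 8α-OH/8β-CH3 and 9α-H in a trans-fused ring B, and the trans hydroxy ester is slow to lactonise.

Step 12
Reactants: 17 benzyl (1R,4aS,5R,6R,8aR)-6-hydroxy-5-(2-methoxy-2-oxoethyl)-1,4a,6-trimethyl-1,2,4a,5,6,7,8,8a-octahydronaphthalene-1-carboxylate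
Product: 18 benzyl (1R,4aS,5R,6R,8aR)-6-acetoxy-5-(2-methoxy-2-oxoethyl)-1,4a,6-trimethyl-1,2,4a,5,6,7,8,8a-octahydronaphthalene-1-carboxylate
Conditions: Ac2O, Me3SiOTf (5 mol %), CH2Cl2, −40 → 0 °C
Reagents that add atoms: acetic anhydride, CC(=O)OC(C)=O
Why: Silyl-triflate-catalysed acylation is fast enough at low temperature to acetylate the hindered equatorial tertiary alcohol before lactonisation or elimination can compete (Lewis-acid-catalysed esterification).

Step 13
Reactants: 18 benzyl (1R,4aS,5R,6R,8aR)-6-acetoxy-5-(2-methoxy-2-oxoethyl)-1,4a,6-trimethyl-1,2,4a,5,6,7,8,8a-octahydronaphthalene-1-carboxylate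
Product: 19 benzyl (1R,4aS,5R,6R,8aR)-6-acetoxy-5-(carboxymethyl)-1,4a,6-trimethyl-1,2,4a,5,6,7,8,8a-octahydronaphthalene-1-carboxylate
Conditions: Me3SnOH, 1,2-dichloroethane, 70 °C; then aq. HCl
Reagents that add atoms: trimethyltin hydroxide, C[Sn](C)(C)O
Why: Me3SnOH hydrolyses the unhindered methyl ester by acyl transfer under near-neutral conditions, whereas the tertiary acetate and the neopentyl benzyl ester are too hindered to react (chemoselective ester hydrolysis).

Step 14
Reactants: 19 benzyl (1R,4aS,5R,6R,8aR)-6-acetoxy-5-(carboxymethyl)-1,4a,6-trimethyl-1,2,4a,5,6,7,8,8a-octahydronaphthalene-1-carboxylate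
Product: 21 benzyl (1R,4aS,5R,6R,8aR)-6-acetoxy-5-(3-diazo-2-oxopropyl)-1,4a,6-trimethyl-1,2,4a,5,6,7,8,8a-octahydronaphthalene-1-carboxylate, via mixed carbonic anhydride 20 (not isolated)
Conditions: i-BuOCOCl, N-methylmorpholine, THF, −15 °C; then Me3SiCHN2, MeCN, 0 °C → rt
Reagents that add atoms: (trimethylsilyl)diazomethane, C[Si](C)(C)C=[N+]=[N-]
Why: Activation as the mixed anhydride and C-acylation of the diazoalkane (first stage of the Arndt–Eistert homologation) gives the diazoketone without exposing the acetoxy acid to HCl.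

Step 15
Reactants: 21 benzyl (1R,4aS,5R,6R,8aR)-6-acetoxy-5-(3-diazo-2-oxopropyl)-1,4a,6-trimethyl-1,2,4a,5,6,7,8,8a-octahydronaphthalene-1-carboxylate
Product: 23 benzyl (1R,4aS,5R,6R,8aR)-6-acetoxy-5-(2-carboxyethyl)-1,4a,6-trimethyl-1,2,4a,5,6,7,8,8a-octahydronaphthalene-1-carboxylate, via ketene 22 (not isolated)
Conditions: PhCO2Ag (10 mol %), Et3N, THF/H2O, rt
Reagents that add atoms: water, O
Why: Silver-catalysed Wolff rearrangement gives the ketene, which water traps as the acid with one more carbon; the migrating C11 is primary and no stereocentre is involved.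

Step 16
Reactants: 23 benzyl (1R,4aS,5R,6R,8aR)-6-acetoxy-5-(2-carboxyethyl)-1,4a,6-trimethyl-1,2,4a,5,6,7,8,8a-octahydronaphthalene-1-carboxylate
Product: 24 (1R,4aS,5R,6R,8aR)-6-acetoxy-5-(2-carboxyethyl)-1,4a,6-trimethyldecahydronaphthalene-1-carboxylic acid (CNP0196050.1)
Conditions: H2 (1 atm), 10% Pd on carbon, EtOAc, rt
Reagents that add atoms: none
Why: Heterogeneous hydrogenation saturates the C1=C2 alkene (no new stereocentre) and cleaves the benzyl ester by hydrogenolysis in the same operation, conditions under which the tertiary acetate is stable.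

Compound list
1 | pent-4-enal | C=CCCC=O | starting material
2 | 3-(triphenylphosphoranylidene)butan-2-one | CC(=O)C(C)=P(c1ccccc1)(c1ccccc1)c1ccccc1 | starting material
3 | (E)-3-methylocta-3,7-dien-2-one | CC(=O)/C(C)=C/CCC=C | intermediate
4 | lithium (E)-3-methylocta-1,3,7-trien-2-olate (not isolated) | [Li]OC(=C)/C(C)=C/CCC=C | intermediate
5 | (E)-3-methyl-2-(triisopropylsilyloxy)octa-1,3,7-triene | C=C(O[Si](C(C)C)(C(C)C)C(C)C)/C(C)=C/CCC=C | intermediate
6 | methacrolein (2-methylprop-2-enal) | CC(=C)C=O | starting material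
7 | (1R,2R)-2-(but-3-en-1-yl)-1,3-dimethyl-4-(triisopropylsilyloxy)cyclohex-3-ene-1-carbaldehyde (4β-CH3, 4α-CHO, 5α-H) | C=CCC[C@@H]1C(C)=C(O[Si](C(C)C)(C(C)C)C(C)C)CC[C@@]1(C)C=O | intermediate
8 | (1R,2R)-2-(but-3-en-1-yl)-1,3-dimethyl-4-(triisopropylsilyloxy)cyclohex-3-ene-1-carboxylic acid | C=CCC[C@@H]1C(C)=C(O[Si](C(C)C)(C(C)C)C(C)C)CC[C@@]1(C)C(=O)O | intermediate
9 | benzyl (1R,2R)-2-(but-3-en-1-yl)-1,3-dimethyl-4-(triisopropylsilyloxy)cyclohex-3-ene-1-carboxylate | C=CCC[C@@H]1C(C)=C(O[Si](C(C)C)(C(C)C)C(C)C)CC[C@@]1(C)C(=O)OCc1ccccc1 | intermediate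
10 | methyl 3,3-dimethoxypropanoate | COC(=O)CC(OC)OC | starting material
11 | benzyl (1R,2R,3S)-2-(but-3-en-1-yl)-3-(1,3-dimethoxy-3-oxopropyl)-1,3-dimethyl-4-oxocyclohexane-1-carboxylate (10β-CH3; both C9 epimers) | C=CCC[C@@H]1[C@@](C)(C(OC)CC(=O)OC)C(=O)CC[C@@]1(C)C(=O)OCc1ccccc1 | intermediate
12 | benzyl (1R,2R,3R)-2-(but-3-en-1-yl)-3-[(E)-3-methoxy-3-oxoprop-1-en-1-yl]-1,3-dimethyl-4-oxocyclohexane-1-carboxylate | C=CCC[C@@H]1[C@@](C)(/C=C/C(=O)OC)C(=O)CC[C@@]1(C)C(=O)OCc1ccccc1 | intermediate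
13 | potassium C1 enolate of 12 (C1–OK, C1=C2; not isolated) | C=CCC[C@@H]1[C@@](C)(/C=C/C(=O)OC)C(O[K])=CC[C@@]1(C)C(=O)OCc1ccccc1 | intermediate
14 | benzyl (1R,5R,6R)-6-(but-3-en-1-yl)-5-[(E)-3-methoxy-3-oxoprop-1-en-1-yl]-1,5-dimethyl-4-(trifluoromethanesulfonyloxy)cyclohex-3-ene-1-carboxylate | C=CCC[C@@H]1[C@@](C)(/C=C/C(=O)OC)C(OS(=O)(=O)C(F)(F)F)=CC[C@@]1(C)C(=O)OCc1ccccc1 | intermediate
15 | benzyl (1R,5R,6R)-6-(but-3-en-1-yl)-5-[(E)-3-methoxy-3-oxoprop-1-en-1-yl]-1,5-dimethylcyclohex-3-ene-1-carboxylate | C=CCC[C@@H]1[C@@](C)(/C=C/C(=O)OC)C=CC[C@@]1(C)C(=O)OCc1ccccc1 | intermediate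
16 | benzyl (1R,5R,6R)-5-[(E)-3-methoxy-3-oxoprop-1-en-1-yl]-1,5-dimethyl-6-(3-oxobutyl)cyclohex-3-ene-1-carboxylate | CC(=O)CC[C@@H]1[C@@](C)(/C=C/C(=O)OC)C=CC[C@@]1(C)C(=O)OCc1ccccc1 | intermediate
17 | benzyl (1R,4aS,5R,6R,8aR)-6-hydroxy-5-(2-methoxy-2-oxoethyl)-1,4a,6-trimethyl-1,2,4a,5,6,7,8,8a-octahydronaphthalene-1-carboxylate (18-benzyl 12-methyl 8α-hydroxy-13,14,15,16-tetranorlabd-1-ene-12,18-dioate; 5α-H, 9α-H, 10β-CH3) | O[C@]1(C)CC[C@@H]2[C@](C)(C=CC[C@@]2(C)C(=O)OCc3ccccc3)[C@H]1CC(=O)OC | intermediate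
18 | benzyl (1R,4aS,5R,6R,8aR)-6-acetoxy-5-(2-methoxy-2-oxoethyl)-1,4a,6-trimethyl-1,2,4a,5,6,7,8,8a-octahydronaphthalene-1-carboxylate | CC(=O)O[C@]1(C)CC[C@@H]2[C@](C)(C=CC[C@@]2(C)C(=O)OCc3ccccc3)[C@H]1CC(=O)OC | intermediate
19 | benzyl (1R,4aS,5R,6R,8aR)-6-acetoxy-5-(carboxymethyl)-1,4a,6-trimethyl-1,2,4a,5,6,7,8,8a-octahydronaphthalene-1-carboxylate | CC(=O)O[C@]1(C)CC[C@@H]2[C@](C)(C=CC[C@@]2(C)C(=O)OCc3ccccc3)[C@H]1CC(=O)O | intermediate
20 | mixed isobutyl carbonic anhydride of 19 (not isolated) | CC(=O)O[C@]1(C)CC[C@@H]2[C@](C)(C=CC[C@@]2(C)C(=O)OCc3ccccc3)[C@H]1CC(=O)OC(=O)OCC(C)C | intermediate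
21 | benzyl (1R,4aS,5R,6R,8aR)-6-acetoxy-5-(3-diazo-2-oxopropyl)-1,4a,6-trimethyl-1,2,4a,5,6,7,8,8a-octahydronaphthalene-1-carboxylate | CC(=O)O[C@]1(C)CC[C@@H]2[C@](C)(C=CC[C@@]2(C)C(=O)OCc3ccccc3)[C@H]1CC(=O)C=[N+]=[N-] | intermediate
22 | benzyl (1R,4aS,5R,6R,8aR)-6-acetoxy-1,4a,6-trimethyl-5-(3-oxoprop-2-en-1-yl)-1,2,4a,5,6,7,8,8a-octahydronaphthalene-1-carboxylate (ketene, not isolated) | CC(=O)O[C@]1(C)CC[C@@H]2[C@](C)(C=CC[C@@]2(C)C(=O)OCc3ccccc3)[C@H]1CC=C=O | intermediate
23 | benzyl (1R,4aS,5R,6R,8aR)-6-acetoxy-5-(2-carboxyethyl)-1,4a,6-trimethyl-1,2,4a,5,6,7,8,8a-octahydronaphthalene-1-carboxylate | CC(=O)O[C@]1(C)CC[C@@H]2[C@](C)(C=CC[C@@]2(C)C(=O)OCc3ccccc3)[C@H]1CCC(=O)O | intermediate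
24 | (1R,4aS,5R,6R,8aR)-6-acetoxy-5-(2-carboxyethyl)-1,4a,6-trimethyldecahydronaphthalene-1-carboxylic acid (8α-acetoxy-14,15,16-trinorlabdane-13,18-dioic acid, CNP0196050.1) | CC(=O)O[C@]1(C)CC[C@@H]2[C@](C)(CCC[C@@]2(C)C(=O)O)[C@H]1CCC(=O)O | target

Total step count: 16. Longest linear sequence: 16 steps (1 → 24).

Steps most likely to fail

Step 3. The cycloaddition may proceed with incomplete exo or enantiofacial discrimination, or the acid may protodesilylate the diene before it reacts. The fallback replaces asymmetric catalysis by resolution. From 5 and 6 the cycloaddition is run with an achiral acid (Tf2NH, 1 mol %, CH2Cl2, −78 °C), under which 2-silyloxy dienes and α-substituted enals are known to combine with exo preference, to give the racemic exo aldehyde F1. Chlorite oxidation as in step 4 gives the racemic acid F2. Fractional crystallisation of its salts with the appropriate 1-phenylethylamine enantiomer should deliver the salt of the (1R,2R) acid F3 (the amine is chosen so that this diastereomer is the less soluble one). Acidification returns 8, where the route is rejoined.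

Step 11. Ring closure through the alternative chair (samarium alkoxide axial) would give the C8 epimer, or the ketone may be reduced without cyclising. The fallback closes ring B by a palladium-mediated conjugate addition and sets C8 afterwards by alkene hydration. From 16, kinetic enolisation on the methyl side (LiN(i-Pr)2, THF, −78 °C, then PhNTf2) gives the terminal enol triflate F4. A reductive Heck-type 6-exo cyclisation onto the enoate (Pd(OAc)2, PPh3, HCO2Na, DMF, 80 °C) should give the exocyclic alkene F5 with the C9 chain equatorial. Mukaiyama hydration (Co(acac)2, PhSiH3, O2), which prefers the 1,1-disubstituted alkene over the ring alkene and should deliver oxygen to C8 from the less hindered α face, returns to the route at 17.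

Step 6. The hindered tetrasubstituted silyl enol ether may react sluggishly with the substituted oxocarbenium ion, or with poor facial control at C10. The fallback introduces C9 as a one-carbon electrophile and builds the enoate by olefination. From 9, trimethyl orthoformate with catalytic Me3SiOTf (CH2Cl2, −78 °C) gives the β-keto acetal F6 through the much smaller dimethoxycarbenium ion. Aqueous acid (TsOH, acetone/H2O) releases the keto aldehyde F7. Wittig olefination with methyl (triphenylphosphoranylidene)acetate (toluene, 80 °C) gives the (E)-enoate and rejoins the route at 12.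

Further compounds
F1 | step 3 | racemic exo aldehyde (7 and its enantiomer) | C=CCC[C@@H]1C(C)=C(O[Si](C(C)C)(C(C)C)C(C)C)CC[C@@]1(C)C=O.C=CCC[C@H]1C(C)=C(O[Si](C(C)C)(C(C)C)C(C)C)CC[C@]1(C)C=O
F2 | step 3 | racemic acid (8 and its enantiomer) | C=CCC[C@@H]1C(C)=C(O[Si](C(C)C)(C(C)C)C(C)C)CC[C@@]1(C)C(=O)O.C=CCC[C@H]1C(C)=C(O[Si](C(C)C)(C(C)C)C(C)C)CC[C@]1(C)C(=O)O
F3 | step 3 | 1-phenylethylammonium salt of 8 (one amine enantiomer; the SMILES omits its configuration) | C=CCC[C@@H]1C(C)=C(O[Si](C(C)C)(C(C)C)C(C)C)CC[C@@]1(C)C(=O)[O-].CC([NH3+])c1ccccc1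
F4 | step 11 | benzyl (1R,5R,6R)-5-[(E)-3-methoxy-3-oxoprop-1-en-1-yl]-1,5-dimethyl-6-[3-(trifluoromethanesulfonyloxy)but-3-en-1-yl]cyclohex-3-ene-1-carboxylate | C=C(OS(=O)(=O)C(F)(F)F)CC[C@@H]1[C@@](C)(/C=C/C(=O)OC)C=CC[C@@]1(C)C(=O)OCc1ccccc1
F5 | step 11 | 18-benzyl 12-methyl 13,14,15,16-tetranorlabda-1,8(17)-diene-12,18-dioate (5α-H, 9α-H, 10β-CH3) | C=C1CC[C@@H]2[C@](C)(C=CC[C@@]2(C)C(=O)OCc3ccccc3)[C@H]1CC(=O)OC
F6 | step 6 | benzyl (1R,2R,3S)-2-(but-3-en-1-yl)-3-(dimethoxymethyl)-1,3-dimethyl-4-oxocyclohexane-1-carboxylate | C=CCC[C@@H]1[C@@](C)(C(OC)OC)C(=O)CC[C@@]1(C)C(=O)OCc1ccccc1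
F7 | step 6 | benzyl (1R,2R,3S)-2-(but-3-en-1-yl)-3-formyl-1,3-dimethyl-4-oxocyclohexane-1-carboxylate | C=CCC[C@@H]1[C@@](C)(C=O)C(=O)CC[C@@]1(C)C(=O)OCc1ccccc1
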